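**Retrosynthetic overview**
- Target ⇒ allylic alcohol with an exocyclic C9=C11 bond (9-H by hydroxyl-directed hydrogenation) ⇒ Δ8(9) tetrasubstituted alkene (8-OH by singlet-oxygen ene reaction).
- Key C9–C11 bond: light-driven nickel/iridium decarboxylative coupling of a bicyclic C9 enol triflate with a C11–C16 acid cut from (S)-citronellol, which brings C13.
- Enol triflate ⇒ cis-fused sulfonyl enone by dissolving-metal reduction, which also removes the sulfone.
- Ring order: ring B is bought as (R)-carvone, which brings C5. Ring A is annulated onto it: the C3–C4 bond by radical allylation of the isopropenyl group, then the C1–C10 bond by Michael closure with angular methylation.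
- C10, C8 and C9 are then set one after another under control of C5.

Assumption: the SMILES is taken as written, i.e. the 5,10-cis-fused (10-epi) labdane (5S,8R,9R,10R,13S), not the trans-fused sclareol series; labdane numbering is used for positions (C1–C10 decalin, C11–C16 side chain, C17 on C8, C18/C19 on C4, C20 on C10).

**Step 1**
Reactants: 1 (R)-(−)-carvone; 2 2,3-bis(phenylsulfonyl)prop-1-ene
Product: 3 (5R)-2-methyl-5-[2-methyl-4-(phenylsulfonyl)pent-4-en-2-yl]cyclohex-2-en-1-one
Conditions: Fe(acac)3 (30 mol%), PhSiH3 (2.5 equiv), 2 (2 equiv), EtOH/(CH2OH)2, 60 °C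
Reagents that add atoms: none
Why: Mukaiyama-type metal-hydride hydrogen atom transfer (MHAT) from the iron hydride to the electron-rich isopropenyl group (the electron-poor enone is left alone) gives the tertiary C4 radical, which adds to the CH2 terminus of 2 and expels PhSO2• (radical SH2′ allylation), forming the C3–C4 bond and the gem-dimethyl carbon without touching the bought C5 centre.

**Step 2**
Reactants: 3
Product: 5 (4aS,8aR)-2,5,5,8a-tetramethyl-7-(phenylsulfonyl)-4a,5,6,7,8,8a-hexahydronaphthalen-1(4H)-one, via ring-closed lithium dienolate 4 (not isolated)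
Conditions: LiN(SiMe3)2 (1.05 equiv), THF (0.02 M), −78 → 0 °C; then MeI (5 equiv), DMPU, 0 °C → rt
Reagents that add atoms: iodomethane, CI
Why: Kinetic α′-deprotonation at C10 and 6-endo-trig intramolecular Michael addition to the vinyl sulfone (C10–C1 bond) close ring A, proton transfer gives dienolate 4, and its angular methylation occurs equatorially on ring A on the face of 5-H because the other face is blocked by the syn-axial C4 methyl, so C10 (R) is set cis-fused under control of C5.

**Step 3**
Reactants: 5
Product: 7 (4aS,8aR)-2,5,5,8a-tetramethyl-3,4,4a,5,6,7,8,8a-octahydronaphthalen-1-yl trifluoromethanesulfonate, via desulfonylated lithium enolate 6 (not isolated)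
Conditions: Li (4.5 equiv), NH3(l)/THF, t-BuOH (2 equiv), −78 °C; NH3 off; then PhNTf2 (1.5 equiv), THF, 0 °C → rt
Reagents that add atoms: N-phenylbis(trifluoromethanesulfonimide), O=S(=O)(N(c1ccccc1)S(=O)(=O)C(F)(F)F)C(F)(F)F
Why: Dissolving-metal (Birch-type) reduction turns the enone into the regiodefined C8=C9 lithium enolate (C10 is quaternary, so it cannot equilibrate) and at the same time cleaves the C2–SO2Ph bond, and O-triflation of the enolate then gives the enol triflate with both stereocentres untouched.

**Step 4**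
Reactants: 8 (S)-(−)-citronellol
Product: 9 (S)-citronellyl acetate [(3S)-3,7-dimethyloct-6-en-1-yl acetate]
Conditions: Ac2O, pyridine, DMAP (cat.), CH2Cl2, 0 °C → rt
Reagents that add atoms: acetic anhydride, CC(=O)OC(C)=O
Why: Standard DMAP-catalysed acetylation of the primary alcohol; the bought C13 centre is not involved and the acetate of the target is in place from here on.

**Step 5**
Reactants: 9
Product: 10 (4S)-6-acetoxy-4-methylhexanoic acid
Conditions: RuCl3·xH2O (2 mol%), NaIO4 (4 equiv), EtOAc/MeCN/H2O, rt
Reagents that add atoms: sodium periodate, [Na+].[O-]I(=O)(=O)=O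
Why: Ruthenium tetroxide-catalysed (Sharpless-type) oxidative cleavage of the trisubstituted alkene gives the acid and acetone, while the acetate and the remote stereocentre are inert.

**Step 6**
Reactants: 7; 10
Product: 11 (3S)-3-methyl-5-[(4aS,8aR)-2,5,5,8a-tetramethyl-3,4,4a,5,6,7,8,8a-octahydronaphthalen-1-yl]pentyl acetate
Conditions: Ir[dF(CF3)ppy]2(dtbbpy)PF6 (2 mol%), NiBr2(dme) (10 mol%), 4,4′-di-tert-butyl-2,2′-bipyridine (15 mol%), Cs2CO3 (1.5 equiv), 10 (1.5 equiv), DMF, 450 nm LEDs, 30 °C
Reagents that add atoms: none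
Why: Proposed new method: the photoexcited iridium complex oxidises the cesium carboxylate of 10, CO2 is lost, and the primary C11 radical is captured by the alkenylnickel formed by oxidative addition of zerovalent nickel into the C9–OTf bond, after which reductive elimination from trivalent nickel forms the C9–C11 bond (no stereocentre is made; C13 is β to the radical and untouched); the closest known reactions are metallaphotoredox decarboxylative alkenylation of acids with vinyl halides and nickel-catalysed reductive alkylation of enol triflates, neither shown for an unactivated primary acid with a fully substituted cycloalkenyl triflate flanked by a quaternary carbon, where the small primary radical and the easy C–O oxidative addition are what should make it work.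

**Step 7**
Reactants: 11
Product: 13 (3S)-5-[(2R,4aS,8aR)-2-hydroxy-2,5,5,8a-tetramethyloctahydronaphthalen-1(2H)-ylidene]-3-methylpentyl acetate, via allylic hydroperoxide 12 (not isolated)
Conditions: O2, meso-tetraphenylporphyrin (0.5 mol%), CH2Cl2, white LEDs, −20 °C; then PPh3 (1.2 equiv), −20 °C → rt
Reagents that add atoms: oxygen, O=O
Why: Schenck ene reaction of singlet oxygen with the tetrasubstituted alkene puts oxygen on C8 and takes H from C11, the group geminal to the bulky quaternary C10 (large-group effect), from the convex α face opposite the axial C1 of ring A, so C8 (R) is set by the ring fusion, and PPh3 reduces the hydroperoxide.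

**Step 8**
Reactants: 13
Product: 14 (3S)-5-[(1R,2R,4aS,8aR)-2-hydroxy-2,5,5,8a-tetramethyldecahydronaphthalen-1-yl]-3-methylpentyl acetate
Conditions: H2 (1 atm), [Ir(cod)(PCy3)(py)]PF6 (5 mol%), CH2Cl2, rt
Reagents that add atoms: none
Why: Hydroxyl-directed hydrogenation, in which the cationic iridium complex binds the tertiary 8-OH and delivers H2 to the same (α, convex) face of the exocyclic C9=C11 bond, gives 9-H cis to 8-OH (9R) and completes the target.

**Compound list**
1 | (R)-(−)-carvone | CC1=CC[C@H](CC1=O)C(C)=C | starting material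
2 | 2,3-bis(phenylsulfonyl)prop-1-ene | C=C(CS(=O)(=O)c1ccccc1)S(=O)(=O)c1ccccc1 | starting material
3 | (5R)-2-methyl-5-[2-methyl-4-(phenylsulfonyl)pent-4-en-2-yl]cyclohex-2-en-1-one | CC1=CC[C@H](CC1=O)C(C)(C)CC(=C)S(=O)(=O)c1ccccc1 | intermediate
4 | lithium dienolate of (4aS)-2,5,5-trimethyl-7-(phenylsulfonyl)-4a,5,6,7,8,8a-hexahydronaphthalen-1(4H)-one (ring A closed; sulfone carbon as epimers; formed in the flask) | [Li]OC1=C2CC(S(=O)(=O)c3ccccc3)CC(C)(C)[C@@H]2CC=C1C | intermediate
5 | (4aS,8aR)-2,5,5,8a-tetramethyl-7-(phenylsulfonyl)-4a,5,6,7,8,8a-hexahydronaphthalen-1(4H)-one (cis-fused; sulfone carbon as epimers) | O=C1[C@]2(C)CC(S(=O)(=O)c3ccccc3)CC(C)(C)[C@@H]2CC=C1C | intermediate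
6 | lithium (4aS,8aR)-2,5,5,8a-tetramethyl-3,4,4a,5,6,7,8,8a-octahydronaphthalen-1-olate (formed in the flask) | [Li]OC=1[C@]2(C)CCCC(C)(C)[C@@H]2CCC=1C | intermediate
7 | (4aS,8aR)-2,5,5,8a-tetramethyl-3,4,4a,5,6,7,8,8a-octahydronaphthalen-1-yl trifluoromethanesulfonate | FC(F)(F)S(=O)(=O)OC=1[C@]2(C)CCCC(C)(C)[C@@H]2CCC=1C | intermediate
8 | (S)-(−)-citronellol | C[C@@H](CCC=C(C)C)CCO | starting material
9 | (S)-citronellyl acetate | CC(=O)OCC[C@@H](C)CCC=C(C)C | intermediate
10 | (4S)-6-acetoxy-4-methylhexanoic acid | CC(=O)OCC[C@@H](C)CCC(=O)O | intermediate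
11 | (3S)-3-methyl-5-[(4aS,8aR)-2,5,5,8a-tetramethyl-3,4,4a,5,6,7,8,8a-octahydronaphthalen-1-yl]pentyl acetate | CC(=O)OCC[C@@H](C)CCC=1[C@]2(C)CCCC(C)(C)[C@@H]2CCC=1C | intermediate
12 | (3S)-5-[(2R,4aS,8aR)-2-hydroperoxy-2,5,5,8a-tetramethyloctahydronaphthalen-1(2H)-ylidene]-3-methylpentyl acetate (C9=C11 geometry not defined; formed in the flask) | CC(=O)OCC[C@@H](C)CC=C1[C@]2(C)CCCC(C)(C)[C@@H]2CC[C@@]1(C)OO | intermediate
13 | (3S)-5-[(2R,4aS,8aR)-2-hydroxy-2,5,5,8a-tetramethyloctahydronaphthalen-1(2H)-ylidene]-3-methylpentyl acetate (C9=C11 geometry not defined) | CC(=O)OCC[C@@H](C)CC=C1[C@]2(C)CCCC(C)(C)[C@@H]2CC[C@@]1(C)O | intermediate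
14 | (3S)-5-[(1R,2R,4aS,8aR)-2-hydroxy-2,5,5,8a-tetramethyldecahydronaphthalen-1-yl]-3-methylpentyl acetate | CC(=O)OCC[C@@H](C)CC[C@@H]1[C@]2(C)CCCC(C)(C)[C@@H]2CC[C@@]1(C)O | target

**Step count and risks**
Total step count: 8. Longest linear sequence: 6 steps (steps 1, 2, 3, 6, 7, 8 from (R)-carvone); steps 4 and 5 make the side-chain acid.

The three steps most likely to fail:

Step 6 (the proposed new coupling). The crowded alkenylnickel may capture the radical slowly, so that reduction of the triflate, radical dimerisation or 1,5-hydrogen shift in the radical take over. The fallback uses known chemistry, sets out from 10 (with 7) and returns at 11. Acid 10 is converted by light-driven iododecarboxylation (PhI(OAc)2, I2, hν, 1,2-dichloroethane, reflux) into (3R)-5-iodo-3-methylpentyl acetate F3. Zinc insertion (Zn dust, LiCl, THF, 40 °C) gives [(3R)-5-acetoxy-3-methylpentyl]zinc iodide F4, which tolerates the acetate. A palladium-catalysed Negishi coupling with triflate 7 (PdCl2(dppf), THF/NMP, 60 °C) gives 11.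

Step 2 (ring A closure and angular methylation). The 6-endo Michael closure may be slow against vinyl sulfone isomerisation or oligomerisation, and the methylation may not be fully cis-selective. The fallback sets out from 1 (with 2) and returns at 5, forming the two ring A bonds in the opposite order. The lithium enolate of 1 (LiN(iPr)2, THF, −78 °C) is alkylated with 2 by SN2′ addition–elimination to give (5R)-2-methyl-6-[2-(phenylsulfonyl)prop-2-en-1-yl]-5-(prop-1-en-2-yl)cyclohex-2-en-1-one F1. A second enolisation and MeI (LiN(SiMe3)2, THF, −78 °C) puts the methyl group trans to the isopropenyl group, the usual outcome for 6-substituted carvones, giving (5S,6R)-2,6-dimethyl-6-[2-(phenylsulfonyl)prop-2-en-1-yl]-5-(prop-1-en-2-yl)cyclohex-2-en-1-one F2. MHAT-initiated 6-endo Giese cyclisation of the isopropenyl-derived radical onto the vinyl sulfone (Fe(acac)3, PhSiH3, EtOH, 60 °C) then gives 5.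

Step 7 (regio- and face selectivity of the ene reaction). Oxygen may add at C9 with H taken from C7 or C17, or the ring A olefin-free face may not be discriminated well enough. The fallback sets out from 11 and returns at 14. Hydroboration (BH3·SMe2, THF, 45 °C) adds boron to the less hindered C8 and hydrogen to C9, syn and from the convex face. Alkaline peroxide work-up (NaOH, H2O2, 50 °C) oxidises with retention and saponifies the acetate, giving (1R,2R,4aS,8aR)-1-[(3S)-5-hydroxy-3-methylpentyl]-2,5,5,8a-tetramethyldecahydronaphthalen-2-ol F5. Selective acetylation of the primary alcohol (Ac2O, pyridine, 0 °C) gives 14.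

**Further compounds**
F1 | step 2 | (5R)-2-methyl-6-[2-(phenylsulfonyl)prop-2-en-1-yl]-5-(prop-1-en-2-yl)cyclohex-2-en-1-one | CC1=CC[C@H](C(CC(=C)S(=O)(=O)c2ccccc2)C1=O)C(C)=C
F2 | step 2 | (5S,6R)-2,6-dimethyl-6-[2-(phenylsulfonyl)prop-2-en-1-yl]-5-(prop-1-en-2-yl)cyclohex-2-en-1-one | CC1=CC[C@H]([C@@](C)(CC(=C)S(=O)(=O)c2ccccc2)C1=O)C(C)=C
F3 | step 6 | (3R)-5-iodo-3-methylpentyl acetate | CC(=O)OCC[C@@H](C)CCI
F4 | step 6 | [(3R)-5-acetoxy-3-methylpentyl]zinc iodide | CC(=O)OCC[C@@H](C)CC[Zn]I
F5 | step 7 | (1R,2R,4aS,8aR)-1-[(3S)-5-hydroxy-3-methylpentyl]-2,5,5,8a-tetramethyldecahydronaphthalen-2-ol | OCC[C@@H](C)CC[C@@H]1[C@]2(C)CCCC(C)(C)[C@@H]2CC[C@@]1(C)O
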